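Remark on numbering: ring A carries the ester on C1, hydroxyls on C2 and C4 and the ether oxygen on C6; ring B carries the ether oxygen on C1', the hydroxyl on C2', methoxyls on C3' and C6' and the prenyl group on C5'.

## Analysis of the target

The target (18) is a diaryl ether without ring fusion. Ring A is a methyl 2,4-dihydroxybenzoate bound through the oxygen on C6 to ring B, a pentasubstituted benzene with oxygen on C1', C2', C3' and C6', a 3-methylbut-2-enyl (prenyl) group on C5' and one hydrogen on C4'. There is no stereocentre, and the prenyl alkene ends in two identical methyl groups, so the whole problem is one of regiochemistry. The sensitive groups are the prenyl group, the three phenols and the ester. The prenyl alkene is protonated easily to a tertiary cation, and its CH2 is benzylic and allylic at once. The phenols sit on electron-rich rings that oxidise readily, and the ester lies within reach of the C2' hydroxyl and could close a seven-membered depsidone lactone. The synthesis is hard for two reasons: the ether oxygen has three ortho substituents around it (C1, C2' and C6'), and the ester must stand on the ring A carbon between the bridge oxygen and a hydroxyl, not on the carbon between the two hydroxyls that metalation or electrophilic attack on a 3,5-dioxygenated phenyl ether would normally choose. The strategy rests on the fact that the ester carbon on C1 and the hydroxyl on C2' face each other across the ether oxygen, so that a carbonyl carbon bound to the C2' oxygen can reach C1 through a seven-membered ring. C1 is flanked by the C2 and C6 oxygens, which makes its C–H acidic in an ester-free precursor, and both carbons ortho to C2' (C1' and C3') are substituted, so an acyl group on the C2' oxygen has no place to go on its own ring.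

## Retrosynthetic reasoning

18 to 17. The last operation releases the two ring A phenols. They are carried as methoxymethyl ethers from the start: these acetals survive base, copper, hydrogenolysis and palladium, they acidify and coordinate in the metalation of the key step, and they come off under acid mild enough for the prenyl group. The forward step has to cleave two aryl acetals without protonating the alkene.

17 to 15 and 16. The C5'–CH2 bond is cut next. The prenyl group is held back until after the key step because its doubly activated CH2 would not survive a lithium amide. Stannane 16 brings the whole five-carbon unit to bromide 15 under neutral conditions that tolerate the free phenol and the ester.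

15 to 14. The C5'–Br bond is cut. In 14 the C2' hydroxyl is free and both its ortho carbons are substituted, so the para carbon C5' is the most nucleophilic site of the molecule. The phenol set free by the key step therefore also directs the halogenation, and no extra step is spent on it.

14 to 11 (key disconnection). The C1–C(=O) bond is cut and the carbonyl carbon is returned to the C2' oxygen as a methyl carbonate. Cutting here and not at the ether avoids a coupling next to an ortho ester on a fully substituted partner. It also avoids an external carboxylation of a ring A anion, which would go to the carbon between the two acetals. In the forward direction a lithium amide generates aryllithium 12 reversibly, the tethered carbonate captures it, and phenoxide 13 is released. One step thus places the ester at the right carbon, delivers it as the methyl ester and frees the C2' phenol.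

11 to 9 and 10. The carbonate O–C(=O) bond is cut; acylation of phenol 9 with chloroformate 10 is routine and puts the future ester carbon in place.

9 to 8, then to 5 and 7. The ether bond is cut at the ring A carbon, so that the aryl halide 7 is symmetric and unhindered and all the crowding lies in the phenoxide of 5. The second catechol oxygen is kept as a benzyl ether in 8. A free, electron-rich catechol would chelate copper, oxidise and could arylate twice, whereas hydrogenolysis of benzyl is orthogonal to the ring A acetals at a stage where no alkene or halide is present.

7 to 6, and 5 to 4, 3, 2 and 1. Bromide 7 comes from 6 by acetal protection. The differentiated catechol 5 comes from 1 by using a formyl group as a latent hydroxyl. Formylation at the only free ortho carbon of 1 gives 2, benzylation gives 3, and oxidative aryl migration through formate 4 turns the formyl carbon into the second oxygen. The two catechol oxygens are never free together.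

## Alternatives that were turned down

Alternative 1: Ring A would be built last by a Diels–Alder reaction. The C1–C2 and C5–C6 bonds are cut, which leads to the aryloxy ynoate A3, made from the prenylated ring B phenol A2, and to the bis-silyloxy diene A4. Cycloaddition, loss of a silyl methyl ether and desilylation would give A1 with both ring A hydroxyls free.
- For it: the polarity of the two partners fixes the ring A pattern without ambiguity, ring A needs no protecting groups, and no strong base is used, so the prenyl group can be present from the start. On regiochemical certainty it is stronger than the chosen route.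
- Against it: A3 is a push–pull ynol ether. Making it requires addition–elimination of the doubly ortho-substituted phenoxide of A2 to a 3-halopropiolate, and the product readily takes up a second phenoxide or water. The aryloxy donor also lowers the dienophile reactivity, and a ketene acetal diene such as A4 tends to add in Michael fashion to open-chain products or to decompose at the temperature then needed. All the work on A2 would be spent before an uncertain step.
- Comparison: the chosen route offers an unproven step on a stable substrate, 11, reached by routine reactions, with the prenyl group added only afterwards.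

Alternative 2: Both bonds to ring A would form in one operation. The C6–O and C1–CO2 bonds are cut, which leads to the silyl triflate A6, the cesium salt of phenol A2 and carbon dioxide A7. A fluoride source releases the aryne, the aryloxide adds at the carbon remote from the neighbouring acetal, and A7 captures the aryl anion next to that acetal to give acid A5.
- For it: this is the most convergent plan. The adjacent alkoxy group controls the aryne regiochemistry reliably, and arynes accept hindered phenoxides without a metal catalyst. On convergence and on forming the crowded ether it is stronger than the chosen route.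
- Against it: an aryl anion formed by aryloxide addition is normally protonated by solvent or by the phenol before it can be carboxylated. A7 also converts the aryloxide reversibly into a carbonate salt, and a three-component coupling with an aryloxide is itself without precedent. A6 needs several steps, and A5 still needs esterification and removal of three acetals.
- Comparison: both plans pass through the same C1 carbanion. The chosen route generates it reversibly and gives it a tethered electrophile, so it does not have to find dissolved A7 before a proton does.

Alternative 3: Only the prenyl bond is addressed. The C5'–CH2 bond is cut and the prenyl group is returned to the C2' oxygen in ether A9. Heating moves it by a [3,3] shift to a blocked ortho carbon and by a second [3,3] shift to C5', giving A8, which has the constitution of 17.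
- For it: no tin, palladium or halogenation is needed. The blocked ortho carbons enforce para delivery and the double inversion returns a linear prenyl group, in the same two steps as bromination and coupling. For this one bond it is as good as or better than the chosen route.
- Against it: it solves the easiest bond. A9 presupposes phenol 14, so the placement of the ester and the crowded ether must be solved by other means. Temperatures near 200 °C would also expose two acetals and an ester lying within reach of the emerging phenol to lactonisation, and the intermediate dienones carry methoxy or aryloxy groups on the sp3 carbon and could aromatise by losing them.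
- Comparison: the chosen strategy answers the ring A problem that this one leaves open. The Claisen–Cope relay is kept as a fallback for the late prenylation.

Key step: step 8

## Route

Step 1
Reactants: 1 2,5-dimethoxyphenol
Product: 2 2-hydroxy-3,6-dimethoxybenzaldehyde
Conditions: (CH2O)n, MgCl2, Et3N, MeCN, reflux; aq HCl work-up
Reagents that add atoms: paraformaldehyde (as formaldehyde), C=O
Why: Magnesium-mediated ortho-formylation (Casnati–Skattebøl): the magnesium phenoxide delivers formaldehyde to the only free ortho carbon and a second formaldehyde oxidises the benzylic alkoxide to the aldehyde; para attack does not compete in this chelation-controlled process.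

Step 2
Reactants: 2 2-hydroxy-3,6-dimethoxybenzaldehyde
Product: 3 2-(benzyloxy)-3,6-dimethoxybenzaldehyde
Conditions: BnBr, K2CO3, DMF, 60 °C
Reagents that add atoms: benzyl bromide, BrCc1ccccc1
Why: Williamson etherification of the chelated phenol; benzyl is chosen because hydrogenolysis can remove it later without touching aryl methoxymethyl ethers.

Step 3
Reactants: 3 2-(benzyloxy)-3,6-dimethoxybenzaldehyde
Product: 5 2-(benzyloxy)-3,6-dimethoxyphenol, via aryl formate 4 (not isolated)
Conditions: mCPBA, CH2Cl2, 0 °C → rt; aq NaHCO3 wash; then K2CO3 (cat.), MeOH, rt
Reagents that add atoms: 3-chloroperoxybenzoic acid, OOC(=O)c1cccc(Cl)c1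
Why: Baeyer–Villiger (Dakin-type) oxidation: the aryl group with two ortho alkoxy donors migrates in preference to hydride to give formate 4, and mild methanolysis should give phenol 5, a catechol with its two oxygens differentiated.

Step 4
Reactants: 6 5-bromobenzene-1,3-diol
Product: 7 1-bromo-3,5-bis(methoxymethoxy)benzene
Conditions: MOMCl, iPr2NEt, CH2Cl2, 0 °C → rt
Reagents that add atoms: chloromethyl methyl ether, COCCl
Why: Standard acetal protection of both phenols; the methoxymethyl ethers are stable to the copper coupling, hydrogenolysis and lithium amide and later assist the metalation.

Step 5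
Reactants: 5 2-(benzyloxy)-3,6-dimethoxyphenol; 7 1-bromo-3,5-bis(methoxymethoxy)benzene
Product: 8 2-(benzyloxy)-3-[3,5-bis(methoxymethoxy)phenoxy]-1,4-dimethoxybenzene
Conditions: CuI (10 mol%), picolinic acid (20 mol%), K3PO4, DMSO, 90 °C
Reagents that add atoms: none
Why: Ullmann diaryl ether coupling with a monovalent copper picolinate catalyst, a system suited to phenols with two ortho substituents; all steric demand lies on the nucleophile, and bromide 7 is unhindered and symmetric, so no regiochemical question arises.

Step 6
Reactants: 8 2-(benzyloxy)-3-[3,5-bis(methoxymethoxy)phenoxy]-1,4-dimethoxybenzene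
Product: 9 2-[3,5-bis(methoxymethoxy)phenoxy]-3,6-dimethoxyphenol
Conditions: H2 (1 atm), 10% Pd/C, EtOAc, rt
Reagents that add atoms: none
Why: Hydrogenolysis of the benzyl ether; the aryl acetals, the diaryl ether and the methyl ethers are inert, and no alkene or halide is present at this stage.

Step 7
Reactants: 9 2-[3,5-bis(methoxymethoxy)phenoxy]-3,6-dimethoxyphenol; 10 methyl chloroformate
Product: 11 2-[3,5-bis(methoxymethoxy)phenoxy]-3,6-dimethoxyphenyl methyl carbonate
Conditions: Et3N, DMAP (cat.), CH2Cl2, 0 °C
Reagents that add atoms: none
Why: O-Acylation of the hindered phenol under nucleophilic catalysis gives the mixed carbonate that carries the future ester carbon.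

Step 8
Reactants: 11 2-[3,5-bis(methoxymethoxy)phenoxy]-3,6-dimethoxyphenyl methyl carbonate
Product: 14 methyl 2-(2-hydroxy-3,6-dimethoxyphenoxy)-4,6-bis(methoxymethoxy)benzoate, via ring A aryllithium 12 (not isolated), via lithium phenoxide 13 (not isolated)
Conditions: lithium 2,2,6,6-tetramethylpiperidide (2.5 equiv, from 2,2,6,6-tetramethylpiperidine 3.0 equiv and n-BuLi 2.5 equiv), THF (0.02 M), −78 → −20 °C; then aq NH4Cl
Reagents that add atoms: none
Why: Proposed new method: a hindered lithium amide, held near ring A by coordination to the carbonate carbonyl, should deprotonate ring A reversibly at the two equivalent carbons between the bridge oxygen and an acetal oxygen and at the carbon between the two acetals, and only aryllithium 12 can add to the carbonate carbonyl, through a seven-membered cyclic transition state (the ring size of the depsidone lactones). The tetrahedral alkoxide then expels the C2' aryloxide, the best leaving group present, which forms the C1–CO2CH3 bond, gives lithium phenoxide 13 irreversibly and drains the metalation equilibrium; lithium at the carbon between the acetals has no electrophile within reach and returns to 11 by proton exchange with the free amine kept in slight excess, while high dilution holds back intermolecular acyl transfer. The closest known reactions are the remote anionic Fries rearrangement of 2-biaryl O-carbamates under lithium amides, which runs through a ring one atom smaller, and the ortho anionic Fries shift of aryl carbonates to salicylate esters; transfer of a carbonate acyl group across a diaryl ether oxygen has not been shown. No ring is closed and no stereocentre is formed. The selectivity needed is of site: ring B has no hydrogen ortho to the carbonate, so the ordinary ortho shift is excluded, the 3,5-dioxygenation of ring A makes the two productive sites identical, and the tether length excludes every other carbon. Lithium 2,2,6,6-tetramethylpiperidide is preferred to LiN(iPr)2 because a methyl carbonate is a better electrophile than a carbamate, and the bulkier, slightly stronger amide should metalate at lower temperature without adding to the carbonyl. Should methoxide leave in place of the aryloxide, the seven-membered lactone so formed would be reopened by lithium methoxide to the same ester phenoxide, so both modes of collapse lead to 13.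

Step 9
Reactants: 14 methyl 2-(2-hydroxy-3,6-dimethoxyphenoxy)-4,6-bis(methoxymethoxy)benzoate
Product: 15 methyl 2-(3-bromo-6-hydroxy-2,5-dimethoxyphenoxy)-4,6-bis(methoxymethoxy)benzoate (bromine on C5', para to the C2' hydroxyl)
Conditions: NBS (1.0 equiv), MeCN, −20 → 0 °C
Reagents that add atoms: N-bromosuccinimide, O=C1CCC(=O)N1Br
Why: Electrophilic aromatic bromination; the phenol freed in step 8 is the strongest donor in the molecule and both its ortho carbons are substituted, so substitution should go to C5', faster than on the ester-bearing, fully etherified ring A.

Step 10
Reactants: 15 methyl 2-(3-bromo-6-hydroxy-2,5-dimethoxyphenoxy)-4,6-bis(methoxymethoxy)benzoate; 16 tributyl(3-methylbut-2-en-1-yl)stannane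
Product: 17 methyl 2-[2-hydroxy-3,6-dimethoxy-5-(3-methylbut-2-en-1-yl)phenoxy]-4,6-bis(methoxymethoxy)benzoate
Conditions: Pd(PPh3)4 (10 mol%), DMF, 100 °C, degassed
Reagents that add atoms: none
Why: Stille coupling: oxidative addition of zerovalent palladium to the aryl bromide, transfer of the allyl unit from tin and reductive elimination at the less substituted allyl terminus should give the linear prenyl arene; the neutral conditions tolerate the free phenol, the ester and the acetals.

Step 11
Reactants: 17 methyl 2-[2-hydroxy-3,6-dimethoxy-5-(3-methylbut-2-en-1-yl)phenoxy]-4,6-bis(methoxymethoxy)benzoate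
Product: 18 methyl 2,4-dihydroxy-6-[2-hydroxy-3,6-dimethoxy-5-(3-methylbut-2-en-1-yl)phenoxy]benzoate
Conditions: HCl (1.25 M in MeOH), 0 °C → rt
Reagents that add atoms: none
Why: Acid-catalysed acetal exchange with methanol removes both methoxymethyl groups as dimethoxymethane; the cold, dilute acid is chosen to spare the trisubstituted alkene, which has no free hydroxyl beside it to cyclise with, and the methyl ester cannot be changed by methanol.

## Compound list

1 | 2,5-dimethoxyphenol | COc1ccc(OC)c(O)c1 | starting material
2 | 2-hydroxy-3,6-dimethoxybenzaldehyde | O=Cc1c(O)c(OC)ccc1OC | intermediate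
3 | 2-(benzyloxy)-3,6-dimethoxybenzaldehyde | O=Cc1c(OCc2ccccc2)c(OC)ccc1OC | intermediate
4 | 2-(benzyloxy)-3,6-dimethoxyphenyl formate | O=COc1c(OCc2ccccc2)c(OC)ccc1OC | intermediate (not isolated)
5 | 2-(benzyloxy)-3,6-dimethoxyphenol | Oc1c(OCc2ccccc2)c(OC)ccc1OC | intermediate
6 | 5-bromobenzene-1,3-diol | Oc1cc(O)cc(Br)c1 | starting material
7 | 1-bromo-3,5-bis(methoxymethoxy)benzene | COCOc1cc(Br)cc(OCOC)c1 | intermediate
8 | 2-(benzyloxy)-3-[3,5-bis(methoxymethoxy)phenoxy]-1,4-dimethoxybenzene | COCOc1cc(OCOC)cc(Oc2c(OCc3ccccc3)c(OC)ccc2OC)c1 | intermediate
9 | 2-[3,5-bis(methoxymethoxy)phenoxy]-3,6-dimethoxyphenol | COCOc1cc(OCOC)cc(Oc2c(O)c(OC)ccc2OC)c1 | intermediate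
10 | methyl chloroformate | COC(=O)Cl | starting material
11 | 2-[3,5-bis(methoxymethoxy)phenoxy]-3,6-dimethoxyphenyl methyl carbonate | COC(=O)Oc1c(OC)ccc(OC)c1Oc1cc(OCOC)cc(OCOC)c1 | intermediate
12 | {2-[2-(methoxycarbonyloxy)-3,6-dimethoxyphenoxy]-4,6-bis(methoxymethoxy)phenyl}lithium | [Li]c1c(OCOC)cc(OCOC)cc1Oc1c(OC(=O)OC)c(OC)ccc1OC | intermediate (not isolated)
13 | lithium 2-[2-(methoxycarbonyl)-3,5-bis(methoxymethoxy)phenoxy]-3,6-dimethoxyphenoxide | [Li+].[O-]c1c(OC)ccc(OC)c1Oc1cc(OCOC)cc(OCOC)c1C(=O)OC | intermediate (not isolated)
14 | methyl 2-(2-hydroxy-3,6-dimethoxyphenoxy)-4,6-bis(methoxymethoxy)benzoate | COC(=O)c1c(OCOC)cc(OCOC)cc1Oc1c(O)c(OC)ccc1OC | intermediate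
15 | methyl 2-(3-bromo-6-hydroxy-2,5-dimethoxyphenoxy)-4,6-bis(methoxymethoxy)benzoate | COC(=O)c1c(OCOC)cc(OCOC)cc1Oc1c(O)c(OC)cc(Br)c1OC | intermediate
16 | tributyl(3-methylbut-2-en-1-yl)stannane | CCCC[Sn](CCCC)(CCCC)CC=C(C)C | starting material
17 | methyl 2-[2-hydroxy-3,6-dimethoxy-5-(3-methylbut-2-en-1-yl)phenoxy]-4,6-bis(methoxymethoxy)benzoate | COC(=O)c1c(OCOC)cc(OCOC)cc1Oc1c(O)c(OC)cc(CC=C(C)C)c1OC | intermediate
18 | methyl 2,4-dihydroxy-6-[2-hydroxy-3,6-dimethoxy-5-(3-methylbut-2-en-1-yl)phenoxy]benzoate | COC(=O)c1c(O)cc(O)cc1Oc1c(O)c(OC)cc(CC=C(C)C)c1OC | target

## Step count and least certain steps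

Total step count: 11. Longest linear sequence: 10 steps (steps 1 to 3 and 5 to 11, from 1 to 18); step 4 prepares 7 on a one-step branch.

Step 8 (key step, proposed new method). The most likely failures are addition of the amide to the carbonate carbonyl, which strips the acyl group and returns 9 on work-up, and metalation between the two acetals followed by intermolecular acyl transfer, which puts the ester on the wrong ring A carbon. Both arise because the productive aryllithium is only a minor equilibrium species and must win by its intramolecular reaction. The fallback uses known reactions only, sets out from phenol 5 and gives up the migration for a coupling with a ring A partner that already carries the ester. Commercial methyl 2,4,6-trihydroxybenzoate is protected on the 4-hydroxyl and on one of the two chelated hydroxyls (MOMCl, iPr2NEt, CH2Cl2) to give methyl 2-hydroxy-4,6-bis(methoxymethoxy)benzoate F1. The remaining phenol is converted with triflic anhydride and pyridine into methyl 2,4-bis(methoxymethoxy)-6-(trifluoromethylsulfonyloxy)benzoate F2. Palladium-catalysed C–O coupling of F2 with 5 (Pd(OAc)2, 2-(di-tert-butylphosphino)-2',4',6'-triisopropylbiphenyl, K3PO4, toluene, 100 °C) should give methyl 2-[2-(benzyloxy)-3,6-dimethoxyphenoxy]-4,6-bis(methoxymethoxy)benzoate F3. Hydrogenolysis (H2, Pd/C, EtOAc) comes back to the route at 14.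

Step 10. Transfer of the allyl unit with allylic transposition would give the branched 1,1-dimethylallyl isomer. Oxidative addition to an electron-rich bromide para to a phenol may also be slow, so that protodebromination and stannane homocoupling compete. The fallback sets out from 15. Stille coupling with allyltributylstannane (Pd(PPh3)4, DMF, 100 °C), which raises no regiochemical question, gives methyl 2-[2-hydroxy-3,6-dimethoxy-5-(prop-2-en-1-yl)phenoxy]-4,6-bis(methoxymethoxy)benzoate F4. Cross-metathesis with excess 2-methylbut-2-ene (second-generation Grubbs catalyst, CH2Cl2, 40 °C) turns the allyl into the prenyl group and comes back to the route at 17.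

Step 9. Bromination of ring A may compete, since its two free carbons each have three oxygen donors, and a second bromination at C4' is possible; the rate difference between a free phenol and aryl ethers is the only control. The fallback sets out from 14 and needs no halogen. O-Alkylation of the C2' phenol with prenyl bromide (K2CO3, acetone, reflux) gives methyl 2-[3,6-dimethoxy-2-(3-methylbut-2-en-1-yloxy)phenoxy]-4,6-bis(methoxymethoxy)benzoate F5. Heating in N,N-diethylaniline at about 190 °C should shift the allyl unit to a substituted ortho carbon, giving a racemic dienone such as methyl 2-{[2,5-dimethoxy-5-(2-methylbut-3-en-2-yl)-6-oxocyclohexa-1,3-dien-1-yl]oxy}-4,6-bis(methoxymethoxy)benzoate F6, and then by a Cope shift to C5'. This comes back to the route at 17, passing by 15.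

Step 5. The two alkoxy groups beside the phenoxide oxygen may slow the coupling enough for hydrodebromination of 7 and oxidative loss of the electron-rich phenoxide to take over at 90 °C. The fallback sets out from 7 and reverses the role of the ring A partner. Bromine–lithium exchange (n-BuLi, THF, −78 °C), B(OiPr)3 and a mild aqueous work-up give [3,5-bis(methoxymethoxy)phenyl]boronic acid F7. Oxidative Chan–Lam coupling of F7 with 5 (Cu(OAc)2, pyridine, 4 Å molecular sieves, CH2Cl2, air, rt), with divalent copper at room temperature, comes back to the route at 8.

Step 11. Protonation of the prenyl alkene, followed by addition of chloride or methanol, may compete with acetal cleavage, above all if the acetal para to the ester is slow to leave. The fallback sets out from 15 and changes the order of events. The acetals are removed before any alkene is present (HCl in MeOH, rt → 40 °C) to give methyl 2-(3-bromo-6-hydroxy-2,5-dimethoxyphenoxy)-4,6-dihydroxybenzoate F8. The Stille coupling with 16 (Pd(PPh3)4, DMF, 100 °C), which tolerates free phenols, is then run last and comes back to the route at 18.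

## Further compounds

F1 | step 8 | methyl 2-hydroxy-4,6-bis(methoxymethoxy)benzoate | COC(=O)c1c(O)cc(OCOC)cc1OCOC
F2 | step 8 | methyl 2,4-bis(methoxymethoxy)-6-(trifluoromethylsulfonyloxy)benzoate | COC(=O)c1c(OCOC)cc(OCOC)cc1OS(=O)(=O)C(F)(F)F
F3 | step 8 | methyl 2-[2-(benzyloxy)-3,6-dimethoxyphenoxy]-4,6-bis(methoxymethoxy)benzoate | COC(=O)c1c(OCOC)cc(OCOC)cc1Oc1c(OCc2ccccc2)c(OC)ccc1OC
F4 | step 10 | methyl 2-[2-hydroxy-3,6-dimethoxy-5-(prop-2-en-1-yl)phenoxy]-4,6-bis(methoxymethoxy)benzoate | COC(=O)c1c(OCOC)cc(OCOC)cc1Oc1c(O)c(OC)cc(CC=C)c1OC
F5 | step 9 | methyl 2-[3,6-dimethoxy-2-(3-methylbut-2-en-1-yloxy)phenoxy]-4,6-bis(methoxymethoxy)benzoate | COC(=O)c1c(OCOC)cc(OCOC)cc1Oc1c(OCC=C(C)C)c(OC)ccc1OC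
F6 | step 9 | methyl 2-{[2,5-dimethoxy-5-(2-methylbut-3-en-2-yl)-6-oxocyclohexa-1,3-dien-1-yl]oxy}-4,6-bis(methoxymethoxy)benzoate (racemic) | COC(=O)c1c(OCOC)cc(OCOC)cc1OC1=C(OC)C=CC(OC)(C(C)(C)C=C)C1=O
F7 | step 5 | [3,5-bis(methoxymethoxy)phenyl]boronic acid | COCOc1cc(OCOC)cc(B(O)O)c1
F8 | step 11 | methyl 2-(3-bromo-6-hydroxy-2,5-dimethoxyphenoxy)-4,6-dihydroxybenzoate | COC(=O)c1c(O)cc(O)cc1Oc1c(O)c(OC)cc(Br)c1OC
A1 | alternative 1 | methyl 2-[3,6-dimethoxy-2-(methoxymethoxy)-5-(3-methylbut-2-en-1-yl)phenoxy]-4,6-dihydroxybenzoate | COC(=O)c1c(O)cc(O)cc1Oc1c(OCOC)c(OC)cc(CC=C(C)C)c1OC
A2 | alternative 1 | 3,6-dimethoxy-2-(methoxymethoxy)-5-(3-methylbut-2-en-1-yl)phenol | Oc1c(OCOC)c(OC)cc(CC=C(C)C)c1OC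
A3 | alternative 1 | methyl 3-[3,6-dimethoxy-2-(methoxymethoxy)-5-(3-methylbut-2-en-1-yl)phenoxy]prop-2-ynoate | COC(=O)C#COc1c(OCOC)c(OC)cc(CC=C(C)C)c1OC
A4 | alternative 1 | 1-methoxy-1,3-bis(trimethylsilyloxy)buta-1,3-diene | C=C(O[Si](C)(C)C)C=C(OC)O[Si](C)(C)C
A5 | alternative 2 | 2-[3,6-dimethoxy-2-(methoxymethoxy)-5-(3-methylbut-2-en-1-yl)phenoxy]-4,6-bis(methoxymethoxy)benzoic acid | OC(=O)c1c(OCOC)cc(OCOC)cc1Oc1c(OCOC)c(OC)cc(CC=C(C)C)c1OC
A6 | alternative 2 | 3,5-bis(methoxymethoxy)-2-(trimethylsilyl)phenyl trifluoromethanesulfonate | COCOc1cc(OCOC)c([Si](C)(C)C)c(OS(=O)(=O)C(F)(F)F)c1
A7 | alternative 2 | carbon dioxide | O=C=O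
A8 | alternative 3 | methyl 2-[2-hydroxy-3,6-dimethoxy-5-(3-methylbut-2-en-1-yl)phenoxy]-4,6-bis(methoxymethoxy)benzoate | COC(=O)c1c(OCOC)cc(OCOC)cc1Oc1c(O)c(OC)cc(CC=C(C)C)c1OC
A9 | alternative 3 | methyl 2-[3,6-dimethoxy-2-(3-methylbut-2-en-1-yloxy)phenoxy]-4,6-bis(methoxymethoxy)benzoate | COC(=O)c1c(OCOC)cc(OCOC)cc1Oc1c(OCC=C(C)C)c(OC)ccc1OC
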